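## The problem

Hansforester A (30) is an open-chain pentaester. Orsellinic acid (ring A), (R)-3-hydroxybutanoic acid (unit B), 2,4-dihydroxy-6-[(R)-2-hydroxypropyl]benzoic acid (ring C), a second (R)-3-hydroxybutanoic acid (unit D) and (R)-1-(3,5-dihydroxyphenyl)propan-2-ol (ring E) are joined head to tail by four ester bonds. No ring has to be closed; the task is the order and manner in which the four esters are made. Two of them (A–B and C–D) are benzoates with two ortho substituents, which form only slowly by attack of a secondary alcohol on the acyl carbon; the other two (B–C and D–E) are 3-acyloxybutanoates of secondary alcohols. The four stereocentres are all R-configured O–CH(CH3)–CH2 carbons, each separated from the next by an ester group and at least one methylene, so none can direct another. Each must come from the chiral pool, an auxiliary, a reagent or a catalyst. The chain is fragile: base eliminates the acyloxy group of either butanoate unit to a crotonate, nucleophiles transesterify, the resorcinol rings are electron-rich, and a free hydroxypropyl arm on ring C lactonises onto the ring C carboxyl, so the last deprotection must be neutral. The feature that permits the key step is the B–C ester: the carbonyl carbon C1 of unit B is bound through oxygen to the methyl-bearing secondary carbon of the ring C side chain. Without that oxygen the compound is a ketone flanked by a secondary stereocentre and a CH2 group, the pattern on which a Baeyer–Villiger oxidation inserts oxygen on the secondary side with retention. The stereocentre is then a C–C stereocentre that an enolate alkylation can set, and the carbinol oxygen of ring C is born acylated.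

## Retrosynthesis

**30 ← 29.** The six O–benzyl bonds are cut last. Benzyl is the one phenol protecting group that leaves under neutral conditions, and the chain C–O bonds are homobenzylic and so not at risk. Precursor 29 is no smaller, but all earlier chemistry can then be run without free phenols. The forward step is a sixfold hydrogenolysis.

**29 ← 22 + 28.** The C–D ester is cut between the carboxyl of ring C and the oxygen of unit D. This divides the five units three to two; a cut at D–E would divide them four to one, and the B–C bond is reserved for the key step. Because acid 22 is a 2,6-disubstituted benzoic acid, the bond is best made with the carboxylate as nucleophile at the carbinol carbon, with inversion. Alcohol 28 therefore carries the 3S configuration. The forward reaction must substitute cleanly without dehydrating the 3-hydroxybutanoate.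

**22 ← 21 ← 20.** After release of the ring C carboxyl from its tert-butyl ester, the key cut removes the oxygen between C1 of unit B and the side-chain carbon of ring C. An ordinary ester disconnection at this bond would need a free ring C alcohol, which lactonises onto the ring C carboxyl. Ketone 20 has the same size as 21, but its skeleton can be assembled by enolate C–C chemistry. The forward oxidation must migrate the secondary carbon in preference to the CH2, retain configuration, and spare two benzyloxy-substituted benzoate rings. It is therefore placed before ring E, the only ring without an acceptor group, is attached.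

**20 ← 18 + 3 (through 19).** The A–B ester is cut at its acyl–oxygen bond. Acylation of the beta-hydroxy ketone 18 with the acid chloride 19 is chosen over an inversion coupling because beta-hydroxy ketones dehydrate under the latter. Installing ring A before the oxidation saves a protecting group, and the aroyloxy group further lowers the migratory aptitude of the competing CH2.

**18 ← 15 + 16; 15 ← 14 ← 13 ← 11 + 10.** The C4–C5 bond of the side chain is cut to methyl ketone 15 and acetaldehyde 16; this asks for a reagent-controlled aldol on the methyl side of the ketone. Ketone 15 goes back through Weinreb amide 14 to imide 13, which is cut at the benzylic C–C bond into propionimide 11 and benzylic bromide 10. The auxiliary alkylation sets the centre that becomes the carbinol of ring C.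

**10 ← 9 ← 8 ← 6 ← 5 ← 4.** A radical bromination of a benzyl-protected orsellinate would be the shortest way to 10. It is set aside because the ring positions between the oxygens and the O–CH2Ph groups compete with the methyl group. Instead the substitution pattern is fixed by electrophilic bromination of alcohol 4 ortho to its hydroxymethyl group. The bromine is exchanged for the tert-butyl ester through an aryllithium, and the alcohol becomes the leaving group. Each step is simple, at the price of length.

**3 ← 2 ← 1.** Ring A comes from methyl orsellinate 1 by benzylation and saponification.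

**28 ← 27 ← 26 ← 23 + 24.** The carbinol of unit D is traced to a ketone (catalytic asymmetric hydrogenation of acetoacetate 27). The acetoacetate comes from alcohol 26, and 26 from aryl bromide 23 and (R)-propylene oxide 24, which supplies the stereocentre of unit E intact.

## Roads not taken

**Alternative 1:** Ring E is built de novo. The cut goes through two C–C bonds of the arene. NaOMe promotes Michael addition of dimethyl malonate (A3) to the (R)-enone A2, which derives from a protected (R)-3-hydroxybutanal. Claisen closure of the methyl ketone enolate onto a malonate ester then gives the cyclohexanedione ester A1. Decarboxylation and dehydrogenation would lead to the 5-alkylresorcinol.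
- Merits: the carbinol centre of unit E comes from the chiral pool, and arene and side chain are made together without an organometallic step.
- Weak points: four to five operations, one of them an oxidative aromatisation beside a silyl ether, for a fragment reached here in one step from 23 and 24. The road says nothing about the esters.
- Comparison: if the ester group of A1 is kept, the product is a ring C type resorcylate with the correct 1,2-relationship, which is as certain in regiochemistry as the five steps from 4 to 10. That carboxyl would be a methyl ester, however, which cannot be unmasked beside the chain esters. For unit E this road is equal in stereochemical certainty and clearly longer.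

**Alternative 2:** The two ortho substituents of ring C are set by aryne insertion. CsF generates the 3,5-bis(benzyloxy)aryne from silyl triflate A5. Malonate A3 adds at the carbon remote from the flanking benzyloxy group, the aryl anion closes onto an ester carbonyl and the four-membered alkoxide opens to give homophthalate A4.
- Merits: both ring C–substituent bonds form in one step with regiochemistry dictated by the alkoxy group. At that point this road is better than the sequence from 4 to 10. The B–C ester would then be made by plain acylation, which is safer than a peracid step on an advanced intermediate.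
- Weak points: A5 needs its own multi-step preparation. The aliphatic ester of A4 must be differentiated, turned into a methyl ketone and reduced asymmetrically. The resulting alcohol closes onto the aromatic methyl ester to a dihydroisocoumarin, and the aromatic methyl ester cannot later be removed selectively.
- Comparison: the chosen plan sets against it a stereocentre made by a reliable auxiliary alkylation, a carbinol oxygen that is never free, and a tert-butyl ester in place from the start.

**Alternative 3:** Unit D is assembled by carbonylative epoxide opening. Co2(CO)8 with a hydroxypyridine co-catalyst opens epoxide 24 at its CH2 carbon, carbonyl insertion follows, and alcohol 26 cleaves the acylcobalt species to give the D–E alcohol A6, the 3R epimer of 28.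
- Merits: one step from 26 and 24, no chiral catalyst, and the stereocentre comes untouched from the chiral pool. This is one step shorter than steps 16 and 17.
- Weak points: the reaction is established with simple alcohols in large excess. With a valuable secondary alcohol as limiting reagent, beta-lactone formation and epoxide isomerisation compete, and pressure equipment is needed. A6 has the configuration for an acylative union, not for the inversion coupling chosen here; the enantiomeric epoxide would be required.
- Comparison: the chosen plan sets against it a hydrogenation that works on a stoichiometric complex alcohol and gives either epimer by choice of ligand. The road does not touch the B–C junction.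

Key step: step 13

Assumption: the isopinocampheylboron enolate of a methyl ketone made with (+)-Ipc2BCl (from (−)-α-pinene) is taken to add to the Si face of acetaldehyde; if the adduct proves to be the 5S epimer, the antipodal borane is used and nothing else changes.

## Route

Step 1
Reactants: 1 methyl orsellinate
Product: 2 methyl 2,4-bis(benzyloxy)-6-methylbenzoate
Conditions: BnBr, K2CO3, DMF, 60 °C
Reagents that add atoms: benzyl bromide, BrCc1ccccc1
Why: Williamson O-benzylation of both phenols; the chelated 2-hydroxyl needs the polar solvent and heat. Benzyl is chosen because it leaves at the end without acid or base.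

Step 2
Reactants: 2 methyl 2,4-bis(benzyloxy)-6-methylbenzoate
Product: 3 2,4-bis(benzyloxy)-6-methylbenzoic acid
Conditions: KOH, DMSO/H2O, 100 °C; then aq. HCl
Reagents that add atoms: potassium hydroxide, [K+].[OH-]
Why: Saponification of a 2,6-disubstituted benzoate needs hydroxide in a dipolar solvent at high temperature; nothing else in 2 is base-sensitive.

Step 3
Reactants: 4 [3,5-bis(benzyloxy)phenyl]methanol
Product: 5 [3,5-bis(benzyloxy)-2-bromophenyl]methanol
Conditions: N-bromosuccinimide (1.0 equiv), CH2Cl2, 0 °C
Reagents that add atoms: N-bromosuccinimide, O=C1CCC(=O)N1Br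
Why: Electrophilic aromatic bromination; the position ortho to CH2OH and para to one benzyloxy group is favoured over the position flanked by two benzyloxy groups, as is usual for 3,5-dialkoxybenzyl alcohols. This fixes where the ring C carboxyl will sit.

Step 4
Reactants: 5 [3,5-bis(benzyloxy)-2-bromophenyl]methanol
Product: 6 {[3,5-bis(benzyloxy)-2-bromobenzyl]oxy}(tert-butyl)dimethylsilane
Conditions: TBSCl, imidazole, DMF, rt
Reagents that add atoms: tert-butyldimethylsilyl chloride, CC(C)(C)[Si](C)(C)Cl
Why: Standard silylation of a primary alcohol, which masks the hydroxyl proton before the lithiation.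

Step 5
Reactants: 6 {[3,5-bis(benzyloxy)-2-bromobenzyl]oxy}(tert-butyl)dimethylsilane
Product: 8 tert-butyl 2,4-bis(benzyloxy)-6-{[(tert-butyldimethylsilyl)oxy]methyl}benzoate, via aryllithium 7 (not isolated)
Conditions: n-BuLi, THF, −78 °C; then Boc2O, −78 → 0 °C
Reagents that add atoms: di-tert-butyl dicarbonate, CC(C)(C)OC(=O)OC(=O)OC(C)(C)C
Why: Bromine–lithium exchange outruns any deprotonation at −78 °C, and acylation of an aryllithium by the dicarbonate gives the tert-butyl ester directly. Low temperature and prompt trapping keep the silyl group from migrating from oxygen to the lithiated carbon.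

Step 6
Reactants: 8 tert-butyl 2,4-bis(benzyloxy)-6-{[(tert-butyldimethylsilyl)oxy]methyl}benzoate
Product: 9 tert-butyl 2,4-bis(benzyloxy)-6-(hydroxymethyl)benzoate
Conditions: HF·pyridine, THF, 0 °C
Reagents that add atoms: none
Why: Fluoride desilylation under non-basic conditions, so that no alkoxide forms that could close onto the neighbouring ester to a phthalide.

Step 7
Reactants: 9 tert-butyl 2,4-bis(benzyloxy)-6-(hydroxymethyl)benzoate
Product: 10 tert-butyl 2,4-bis(benzyloxy)-6-(bromomethyl)benzoate
Conditions: CBr4, PPh3, CH2Cl2, 0 °C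
Reagents that add atoms: carbon tetrabromide, BrC(Br)(Br)Br
Why: Appel bromination converts the benzylic alcohol into the bromide under neutral conditions. 10 is used at once because slow closure to a phthalide with loss of tert-butyl bromide is its likely decomposition path.

Step 8
Reactants: 11 (4S)-4-benzyl-3-propanoyl-1,3-oxazolidin-2-one; 10 tert-butyl 2,4-bis(benzyloxy)-6-(bromomethyl)benzoate
Product: 13 tert-butyl 2,4-bis(benzyloxy)-6-{(2R)-3-[(4S)-4-benzyl-2-oxo-1,3-oxazolidin-3-yl]-2-methyl-3-oxopropyl}benzoate, via sodium enolate 12 (not isolated)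
Conditions: NaN(SiMe3)2, THF, −78 °C; then 10, −78 → −40 °C
Reagents that add atoms: none
Why: Evans asymmetric alkylation: the chelated sodium Z-enolate is attacked by the benzylic bromide on the face opposite the 4-benzyl group. This sets the 2R centre that later becomes the carbinol carbon of ring C.

Step 9
Reactants: 13 tert-butyl 2,4-bis(benzyloxy)-6-{(2R)-3-[(4S)-4-benzyl-2-oxo-1,3-oxazolidin-3-yl]-2-methyl-3-oxopropyl}benzoate
Product: 14 tert-butyl 2,4-bis(benzyloxy)-6-{(2R)-3-[methoxy(methyl)amino]-2-methyl-3-oxopropyl}benzoate
Conditions: MeONHMe·HCl, AlMe3, CH2Cl2, −10 → 0 °C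
Reagents that add atoms: N,O-dimethylhydroxylamine hydrochloride, CNOC.Cl
Why: Aluminium amide transamination of the N-acyloxazolidinone to the Weinreb amide removes the auxiliary without touching the hindered tert-butyl benzoate or the alpha centre.

Step 10
Reactants: 14 tert-butyl 2,4-bis(benzyloxy)-6-{(2R)-3-[methoxy(methyl)amino]-2-methyl-3-oxopropyl}benzoate
Product: 15 tert-butyl 2,4-bis(benzyloxy)-6-[(2R)-2-methyl-3-oxobutyl]benzoate
Conditions: MeMgBr, THF, 0 °C
Reagents that add atoms: methylmagnesium bromide, C[Mg]Br
Why: Weinreb ketone synthesis; the chelated tetrahedral intermediate stops at the ketone stage, and the 2,6-disubstituted tert-butyl benzoate is inert to the Grignard reagent at 0 °C.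

Step 11
Reactants: 15 tert-butyl 2,4-bis(benzyloxy)-6-[(2R)-2-methyl-3-oxobutyl]benzoate; 16 acetaldehyde
Product: 18 tert-butyl 2,4-bis(benzyloxy)-6-[(2R,5R)-5-hydroxy-2-methyl-3-oxohexyl]benzoate, via boron enolate 17 (not isolated)
Conditions: (+)-Ipc2BCl, Et3N, Et2O, 0 °C; then 16, −78 → −20 °C; then H2O2, pH 7 buffer, MeOH, 0 °C
Reagents that add atoms: none
Why: Paterson boron aldol: the chloroborane and Et3N enolise the methyl group regioselectively, and the isopinocampheyl ligands direct the enolate to the Si face of acetaldehyde to set the 5R carbinol. The alpha centre is untouched because the enolate forms on the other side of the carbonyl, and the minor 5S adduct is a diastereomer that can be removed.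

Step 12
Reactants: 3 2,4-bis(benzyloxy)-6-methylbenzoic acid; 18 tert-butyl 2,4-bis(benzyloxy)-6-[(2R,5R)-5-hydroxy-2-methyl-3-oxohexyl]benzoate
Product: 20 tert-butyl 2,4-bis(benzyloxy)-6-[(2R,5R)-5-{[2,4-bis(benzyloxy)-6-methylbenzoyl]oxy}-2-methyl-3-oxohexyl]benzoate, via acid chloride 19 (not isolated)
Conditions: 3, (COCl)2, DMF (cat.), CH2Cl2, 0 °C → rt, evaporation; then 18, pyridine, DMAP (cat.), CH2Cl2, 0 °C → rt
Reagents that add atoms: none
Why: Acylation by the chloride of an electron-rich 2,6-disubstituted benzoic acid, which reacts through an acylium-like transition state and so tolerates its own hindrance. Pyridine is too weak a base to trigger retro-aldol cleavage or beta-elimination at these temperatures.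

Step 13
Reactants: 20 tert-butyl 2,4-bis(benzyloxy)-6-[(2R,5R)-5-{[2,4-bis(benzyloxy)-6-methylbenzoyl]oxy}-2-methyl-3-oxohexyl]benzoate
Product: 21 tert-butyl 2,4-bis(benzyloxy)-6-[(2R)-2-({(3R)-3-{[2,4-bis(benzyloxy)-6-methylbenzoyl]oxy}butanoyl}oxy)propyl]benzoate
Conditions: m-CPBA, NaHCO3, CH2Cl2, rt, dark
Reagents that add atoms: 3-chloroperoxybenzoic acid, OOC(=O)c1cccc(Cl)c1
Why: Baeyer–Villiger oxidation: the peracid adds to the ketone carbonyl to give the Criegee adduct, and the group antiperiplanar to the O–O bond that best bears positive charge, the methyl-bearing secondary carbon C2, shifts from carbon to oxygen as 3-chlorobenzoate leaves. The closest known reaction type is the peracid oxidation of acyclic alkyl sec-alkyl ketones to sec-alkyl esters. No ring is closed and no stereocentre is created; the shift is concerted and suprafacial, so the 2R centre of step 8 becomes the R carbinol centre of ring C with retention. The required regioselectivity, secondary over primary migration, follows from the substitution pattern and is reinforced by the aroyloxy group beta to the competing CH2. The required chemoselectivity over the arenes rests on the mild peracid, on the ester group that each ring carries, and on ring E not yet being present. Solid NaHCO3 keeps the medium from enolising the ketone, which would epimerise C2 or expel the beta-aroyloxy group before insertion.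

Step 14
Reactants: 21 tert-butyl 2,4-bis(benzyloxy)-6-[(2R)-2-({(3R)-3-{[2,4-bis(benzyloxy)-6-methylbenzoyl]oxy}butanoyl}oxy)propyl]benzoate
Product: 22 2,4-bis(benzyloxy)-6-[(2R)-2-({(3R)-3-{[2,4-bis(benzyloxy)-6-methylbenzoyl]oxy}butanoyl}oxy)propyl]benzoic acid
Conditions: CF3CO2H/CH2Cl2 (1:4), 0 °C
Reagents that add atoms: none
Why: Acidolysis of the tert-butyl ester by alkyl–oxygen cleavage, sterically accelerated in a 2,6-disubstituted benzoate. Secondary alkyl esters and aryl benzyl ethers survive brief cold acid.

Step 15
Reactants: 23 1,3-bis(benzyloxy)-5-bromobenzene; 24 (R)-propylene oxide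
Product: 26 (2R)-1-[3,5-bis(benzyloxy)phenyl]propan-2-ol, via arylmagnesium bromide 25 (not isolated)
Conditions: Mg, THF, reflux; then CuI (10 mol %), 24, −30 → 0 °C
Reagents that add atoms: none
Why: Copper-catalysed opening of a terminal epoxide by an aryl Grignard reagent at the CH2 carbon. The stereocentre of 24 is not involved and is carried over as the R carbinol of ring E.

Step 16
Reactants: 26 (2R)-1-[3,5-bis(benzyloxy)phenyl]propan-2-ol
Product: 27 (2R)-1-[3,5-bis(benzyloxy)phenyl]propan-2-yl 3-oxobutanoate
Conditions: 2,2,6-trimethyl-4H-1,3-dioxin-4-one, toluene, 110 °C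
Reagents that add atoms: 2,2,6-trimethyl-4H-1,3-dioxin-4-one, CC1=CC(=O)OC(C)(C)O1
Why: Thermal cycloreversion of the dioxinone gives acetylketene, which the secondary alcohol traps to the acetoacetate under neutral conditions.

Step 17
Reactants: 27 (2R)-1-[3,5-bis(benzyloxy)phenyl]propan-2-yl 3-oxobutanoate
Product: 28 (2R)-1-[3,5-bis(benzyloxy)phenyl]propan-2-yl (3S)-3-hydroxybutanoate
Conditions: H2 (50 atm), RuCl2[(S)-BINAP] (1 mol %), MeOH/CH2Cl2, 30 °C
Reagents that add atoms: none
Why: Noyori asymmetric hydrogenation of a beta-keto ester; the (S)-BINAP ligand sets the 3S alcohol by catalyst control and the remote centre of ring E has no influence. The ruthenium catalyst does not cleave aryl benzyl ethers.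

Step 18
Reactants: 22 2,4-bis(benzyloxy)-6-[(2R)-2-({(3R)-3-{[2,4-bis(benzyloxy)-6-methylbenzoyl]oxy}butanoyl}oxy)propyl]benzoic acid; 28 (2R)-1-[3,5-bis(benzyloxy)phenyl]propan-2-yl (3S)-3-hydroxybutanoate
Product: 29 hexa-O-benzyl Hansforester A (all six phenols of 30 as benzyl ethers)
Conditions: PPh3, diisopropyl azodicarboxylate, toluene, 0 °C → rt
Reagents that add atoms: none
Why: Mitsunobu esterification: the hindered acid 22 reacts as a carboxylate nucleophile at the activated carbinol carbon of 28, so hindrance at its carbonyl is irrelevant. SN2 inversion converts 3S into the 3R centre of unit D.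

Step 19
Reactants: 29 hexa-O-benzyl Hansforester A
Product: 30 Hansforester A
Conditions: H2 (1 atm), 10% Pd/C, EtOAc, rt
Reagents that add atoms: none
Why: Hydrogenolysis of six aryl benzyl ethers under neutral conditions; the chain C–O bonds are homobenzylic, not benzylic, and stay intact.

## Compound list

1 | methyl orsellinate (methyl 2,4-dihydroxy-6-methylbenzoate) | COC(=O)c1c(C)cc(O)cc1O | starting material
2 | methyl 2,4-bis(benzyloxy)-6-methylbenzoate | COC(=O)c1c(C)cc(OCc2ccccc2)cc1OCc1ccccc1 | intermediate
3 | 2,4-bis(benzyloxy)-6-methylbenzoic acid | Cc1cc(OCc2ccccc2)cc(OCc2ccccc2)c1C(=O)O | intermediate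
4 | [3,5-bis(benzyloxy)phenyl]methanol | OCc1cc(OCc2ccccc2)cc(OCc2ccccc2)c1 | starting material
5 | [3,5-bis(benzyloxy)-2-bromophenyl]methanol | OCc1cc(OCc2ccccc2)cc(OCc2ccccc2)c1Br | intermediate
6 | {[3,5-bis(benzyloxy)-2-bromobenzyl]oxy}(tert-butyl)dimethylsilane | CC(C)(C)[Si](C)(C)OCc1cc(OCc2ccccc2)cc(OCc2ccccc2)c1Br | intermediate
7 | [2,4-bis(benzyloxy)-6-{[(tert-butyldimethylsilyl)oxy]methyl}phenyl]lithium (aryllithium) | CC(C)(C)[Si](C)(C)OCc1cc(OCc2ccccc2)cc(OCc2ccccc2)c1[Li] | intermediate
8 | tert-butyl 2,4-bis(benzyloxy)-6-{[(tert-butyldimethylsilyl)oxy]methyl}benzoate | CC(C)(C)[Si](C)(C)OCc1cc(OCc2ccccc2)cc(OCc2ccccc2)c1C(=O)OC(C)(C)C | intermediate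
9 | tert-butyl 2,4-bis(benzyloxy)-6-(hydroxymethyl)benzoate | OCc1cc(OCc2ccccc2)cc(OCc2ccccc2)c1C(=O)OC(C)(C)C | intermediate
10 | tert-butyl 2,4-bis(benzyloxy)-6-(bromomethyl)benzoate | BrCc1cc(OCc2ccccc2)cc(OCc2ccccc2)c1C(=O)OC(C)(C)C | intermediate
11 | (4S)-4-benzyl-3-propanoyl-1,3-oxazolidin-2-one | CCC(=O)N1C(=O)OC[C@@H]1Cc1ccccc1 | starting material
12 | sodium (Z)-enolate of 11 | C/C=C(\[O-])N1C(=O)OC[C@@H]1Cc1ccccc1.[Na+] | intermediate
13 | tert-butyl 2,4-bis(benzyloxy)-6-{(2R)-3-[(4S)-4-benzyl-2-oxo-1,3-oxazolidin-3-yl]-2-methyl-3-oxopropyl}benzoate | O=C1OC[C@H](Cc2ccccc2)N1C(=O)[C@H](C)Cc1cc(OCc2ccccc2)cc(OCc2ccccc2)c1C(=O)OC(C)(C)C | intermediate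
14 | tert-butyl 2,4-bis(benzyloxy)-6-{(2R)-3-[methoxy(methyl)amino]-2-methyl-3-oxopropyl}benzoate | CON(C)C(=O)[C@H](C)Cc1cc(OCc2ccccc2)cc(OCc2ccccc2)c1C(=O)OC(C)(C)C | intermediate
15 | tert-butyl 2,4-bis(benzyloxy)-6-[(2R)-2-methyl-3-oxobutyl]benzoate | CC(=O)[C@H](C)Cc1cc(OCc2ccccc2)cc(OCc2ccccc2)c1C(=O)OC(C)(C)C | intermediate
16 | acetaldehyde | CC=O | starting material
17 | bis[(+)-isopinocampheyl]boron enolate of 15 | C=C(OB([C@H]1C[C@H]2C[C@@H]([C@@H]1C)C2(C)C)[C@H]1C[C@H]2C[C@@H]([C@@H]1C)C2(C)C)[C@H](C)Cc1cc(OCc2ccccc2)cc(OCc2ccccc2)c1C(=O)OC(C)(C)C | intermediate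
18 | tert-butyl 2,4-bis(benzyloxy)-6-[(2R,5R)-5-hydroxy-2-methyl-3-oxohexyl]benzoate | C[C@@H](O)CC(=O)[C@H](C)Cc1cc(OCc2ccccc2)cc(OCc2ccccc2)c1C(=O)OC(C)(C)C | intermediate
19 | 2,4-bis(benzyloxy)-6-methylbenzoyl chloride | Cc1cc(OCc2ccccc2)cc(OCc2ccccc2)c1C(=O)Cl | intermediate
20 | tert-butyl 2,4-bis(benzyloxy)-6-[(2R,5R)-5-{[2,4-bis(benzyloxy)-6-methylbenzoyl]oxy}-2-methyl-3-oxohexyl]benzoate (ketone A-B-C) | Cc1cc(OCc2ccccc2)cc(OCc2ccccc2)c1C(=O)O[C@H](C)CC(=O)[C@H](C)Cc1cc(OCc2ccccc2)cc(OCc2ccccc2)c1C(=O)OC(C)(C)C | intermediate
21 | tert-butyl 2,4-bis(benzyloxy)-6-[(2R)-2-({(3R)-3-{[2,4-bis(benzyloxy)-6-methylbenzoyl]oxy}butanoyl}oxy)propyl]benzoate (ester A-B-C) | Cc1cc(OCc2ccccc2)cc(OCc2ccccc2)c1C(=O)O[C@H](C)CC(=O)O[C@H](C)Cc1cc(OCc2ccccc2)cc(OCc2ccccc2)c1C(=O)OC(C)(C)C | intermediate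
22 | 2,4-bis(benzyloxy)-6-[(2R)-2-({(3R)-3-{[2,4-bis(benzyloxy)-6-methylbenzoyl]oxy}butanoyl}oxy)propyl]benzoic acid (acid A-B-C) | Cc1cc(OCc2ccccc2)cc(OCc2ccccc2)c1C(=O)O[C@H](C)CC(=O)O[C@H](C)Cc1cc(OCc2ccccc2)cc(OCc2ccccc2)c1C(=O)O | intermediate
23 | 1,3-bis(benzyloxy)-5-bromobenzene | Brc1cc(OCc2ccccc2)cc(OCc2ccccc2)c1 | starting material
24 | (R)-propylene oxide [(2R)-2-methyloxirane] | C[C@@H]1CO1 | starting material
25 | [3,5-bis(benzyloxy)phenyl]magnesium bromide | Br[Mg]c1cc(OCc2ccccc2)cc(OCc2ccccc2)c1 | intermediate
26 | (2R)-1-[3,5-bis(benzyloxy)phenyl]propan-2-ol | C[C@@H](O)Cc1cc(OCc2ccccc2)cc(OCc2ccccc2)c1 | intermediate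
27 | (2R)-1-[3,5-bis(benzyloxy)phenyl]propan-2-yl 3-oxobutanoate | CC(=O)CC(=O)O[C@H](C)Cc1cc(OCc2ccccc2)cc(OCc2ccccc2)c1 | intermediate
28 | (2R)-1-[3,5-bis(benzyloxy)phenyl]propan-2-yl (3S)-3-hydroxybutanoate | C[C@H](O)CC(=O)O[C@H](C)Cc1cc(OCc2ccccc2)cc(OCc2ccccc2)c1 | intermediate
29 | hexa-O-benzyl Hansforester A | Cc1cc(OCc2ccccc2)cc(OCc2ccccc2)c1C(=O)O[C@H](C)CC(=O)O[C@H](C)Cc1cc(OCc2ccccc2)cc(OCc2ccccc2)c1C(=O)O[C@H](C)CC(=O)O[C@H](C)Cc1cc(OCc2ccccc2)cc(OCc2ccccc2)c1 | intermediate
30 | Hansforester A | Cc1cc(O)cc(O)c1C(=O)O[C@H](C)CC(=O)O[C@H](C)Cc1cc(O)cc(O)c1C(=O)O[C@H](C)CC(=O)O[C@H](C)Cc1cc(O)cc(O)c1 | target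

## Step count and least certain steps

Total step count: 19. Longest linear sequence: 14 steps (steps 3 to 14, 18 and 19, from alcohol 4).

**Step 13 (key step).** The most likely failure is slow oxygen insertion with the mild peracid. Forcing it with a stronger peracid such as buffered CF3CO3H invites electrophilic hydroxylation of the benzyloxy-substituted rings, and long exposure invites enolisation with epimerisation at C2 or loss of the aroyloxy group. The fallback gives up the insertion and makes the B–C ester by acylating a ring C alcohol that comes from epoxide 24. It sets out from alcohol 26 and acid chloride 19 and returns to the route at 21.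
- 26 is silylated (TBSCl, imidazole) to the silyl ether F1.
- N-Bromosuccinimide brominates ortho to the side chain to give the aryl bromide F2.
- Bromine–lithium exchange and trapping with Boc2O give the tert-butyl ester F3.
- HF·pyridine gives the ring C alcohol F4, which is handled cold and without acid or base because it can lactonise.
- In parallel, 19 acylates commercial tert-butyl (R)-3-hydroxybutanoate to the diester F5, and CF3CO2H releases the A–B acid F6.
- Carbodiimide coupling of F4 with F6 (EDC·HCl, catalytic DMAP, 0 °C) gives 21.

**Step 11.** The most likely failure is poor facial selectivity. Isopinocampheylboron enolates of methyl ketones are only moderately selective, the two centres are 1,4-related across the carbonyl so the existing one gives little help, and the epimers may be hard to separate. The sense of induction also rests on the assumption stated above. The fallback replaces the aldol induction by a catalytic conjugate borylation; it sets out from 15 and returns at 18.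
- An unselective lithium aldol (LDA, then 16) gives the C5-epimeric aldol mixture F7.
- Mesylation and elimination (MsCl, Et3N) give the E-enone F8.
- CuCl/NaOt-Bu with (R)-1-[(S)-2-(diphenylphosphino)ferrocenyl]ethyldicyclohexylphosphine or its enantiomer, whichever delivers the R carbinol, with B2pin2 and MeOH adds boron to the beta carbon to give the boronate F9.
- NaBO3 oxidises the C–B bond with retention to give 18.

**Step 12.** The most likely failure is acyl transfer from the hindered chloride being slower than base-induced loss of the aroyloxy group from the product (E1cB to the enone) or retro-aldol cleavage of 18. The fallback moves the acylation behind the oxygen insertion, where the substrate is a beta-hydroxy ester and no longer a ketone. It sets out from 18 and returns at 21.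
- TBSOTf/2,6-lutidine gives the silyloxy ketone F10.
- m-CPBA/NaHCO3 gives the silyloxy ester F11.
- HF·pyridine gives the hydroxy ester F12.
- 19 with pyridine and catalytic DMAP then gives 21.

**Step 18.** The most likely failure is dehydration of the activated beta-hydroxy ester to the crotonate instead of substitution, or incomplete inversion with so hindered an acid. The fallback forms the same ester by acyl substitution with retention. It sets out from 27 and 22 and returns at 29.
- Hydrogenation of 27 with RuCl2[(R)-BINAP] gives the 3R alcohol F13.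
- 22 with (COCl)2 and catalytic DMF gives the acid chloride F14.
- The two are joined with pyridine and catalytic DMAP to give 29.

**Step 9.** The most likely failure is attack of the aluminium amide at the ring carbonyl of the oxazolidinone instead of the alpha-branched acyl carbonyl, which opens the auxiliary. The fallback cleaves the imide with a nucleophile that prefers the exocyclic carbonyl. It sets out from 13 and returns at 14.
- LiOH/H2O2 gives the carboxylic acid F15.
- EDC·HCl, N,O-dimethylhydroxylamine hydrochloride and N-methylmorpholine give 14.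

## Further compounds

F1 | step 13 | tert-butyl{[(2R)-1-(3,5-bis(benzyloxy)phenyl)propan-2-yl]oxy}dimethylsilane | CC(C)(C)[Si](C)(C)O[C@H](C)Cc1cc(OCc2ccccc2)cc(OCc2ccccc2)c1
F2 | step 13 | {[(2R)-1-(3,5-bis(benzyloxy)-2-bromophenyl)propan-2-yl]oxy}(tert-butyl)dimethylsilane | CC(C)(C)[Si](C)(C)O[C@H](C)Cc1cc(OCc2ccccc2)cc(OCc2ccccc2)c1Br
F3 | step 13 | tert-butyl 2,4-bis(benzyloxy)-6-{(2R)-2-[(tert-butyldimethylsilyl)oxy]propyl}benzoate | CC(C)(C)[Si](C)(C)O[C@H](C)Cc1cc(OCc2ccccc2)cc(OCc2ccccc2)c1C(=O)OC(C)(C)C
F4 | step 13 | tert-butyl 2,4-bis(benzyloxy)-6-[(2R)-2-hydroxypropyl]benzoate | C[C@@H](O)Cc1cc(OCc2ccccc2)cc(OCc2ccccc2)c1C(=O)OC(C)(C)C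
F5 | step 13 | tert-butyl (3R)-3-{[2,4-bis(benzyloxy)-6-methylbenzoyl]oxy}butanoate | Cc1cc(OCc2ccccc2)cc(OCc2ccccc2)c1C(=O)O[C@H](C)CC(=O)OC(C)(C)C
F6 | step 13 | (3R)-3-{[2,4-bis(benzyloxy)-6-methylbenzoyl]oxy}butanoic acid | Cc1cc(OCc2ccccc2)cc(OCc2ccccc2)c1C(=O)O[C@H](C)CC(=O)O
F7 | step 11 | tert-butyl 2,4-bis(benzyloxy)-6-[(2R)-5-hydroxy-2-methyl-3-oxohexyl]benzoate (mixture of C5 epimers) | CC(O)CC(=O)[C@H](C)Cc1cc(OCc2ccccc2)cc(OCc2ccccc2)c1C(=O)OC(C)(C)C
F8 | step 11 | tert-butyl 2,4-bis(benzyloxy)-6-[(2R,4E)-2-methyl-3-oxohex-4-en-1-yl]benzoate | C/C=C/C(=O)[C@H](C)Cc1cc(OCc2ccccc2)cc(OCc2ccccc2)c1C(=O)OC(C)(C)C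
F9 | step 11 | tert-butyl 2,4-bis(benzyloxy)-6-[(2R,5R)-2-methyl-3-oxo-5-(4,4,5,5-tetramethyl-1,3,2-dioxaborolan-2-yl)hexyl]benzoate | C[C@@H](B1OC(C)(C)C(C)(C)O1)CC(=O)[C@H](C)Cc1cc(OCc2ccccc2)cc(OCc2ccccc2)c1C(=O)OC(C)(C)C
F10 | step 12 | tert-butyl 2,4-bis(benzyloxy)-6-{(2R,5R)-5-[(tert-butyldimethylsilyl)oxy]-2-methyl-3-oxohexyl}benzoate | C[C@@H](O[Si](C)(C)C(C)(C)C)CC(=O)[C@H](C)Cc1cc(OCc2ccccc2)cc(OCc2ccccc2)c1C(=O)OC(C)(C)C
F11 | step 12 | tert-butyl 2,4-bis(benzyloxy)-6-[(2R)-2-({(3R)-3-[(tert-butyldimethylsilyl)oxy]butanoyl}oxy)propyl]benzoate | C[C@@H](O[Si](C)(C)C(C)(C)C)CC(=O)O[C@H](C)Cc1cc(OCc2ccccc2)cc(OCc2ccccc2)c1C(=O)OC(C)(C)C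
F12 | step 12 | tert-butyl 2,4-bis(benzyloxy)-6-[(2R)-2-{[(3R)-3-hydroxybutanoyl]oxy}propyl]benzoate | C[C@@H](O)CC(=O)O[C@H](C)Cc1cc(OCc2ccccc2)cc(OCc2ccccc2)c1C(=O)OC(C)(C)C
F13 | step 18 | (2R)-1-[3,5-bis(benzyloxy)phenyl]propan-2-yl (3R)-3-hydroxybutanoate | C[C@@H](O)CC(=O)O[C@H](C)Cc1cc(OCc2ccccc2)cc(OCc2ccccc2)c1
F14 | step 18 | 2,4-bis(benzyloxy)-6-[(2R)-2-({(3R)-3-{[2,4-bis(benzyloxy)-6-methylbenzoyl]oxy}butanoyl}oxy)propyl]benzoyl chloride | Cc1cc(OCc2ccccc2)cc(OCc2ccccc2)c1C(=O)O[C@H](C)CC(=O)O[C@H](C)Cc1cc(OCc2ccccc2)cc(OCc2ccccc2)c1C(=O)Cl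
F15 | step 9 | (2R)-3-[3,5-bis(benzyloxy)-2-(tert-butoxycarbonyl)phenyl]-2-methylpropanoic acid | OC(=O)[C@H](C)Cc1cc(OCc2ccccc2)cc(OCc2ccccc2)c1C(=O)OC(C)(C)C
A1 | alternative 1 | methyl 2,4-dioxo-6-[(R)-2-(tert-butyldimethylsilyloxy)propyl]cyclohexane-1-carboxylate | COC(=O)C1C(=O)CC(=O)CC1C[C@@H](C)O[Si](C)(C)C(C)(C)C
A2 | alternative 1 | (3E,6R)-6-[(tert-butyldimethylsilyl)oxy]hept-3-en-2-one | CC(=O)/C=C/C[C@@H](C)O[Si](C)(C)C(C)(C)C
A3 | alternative 1 | dimethyl malonate | COC(=O)CC(=O)OC
A4 | alternative 2 | dimethyl 3,5-bis(benzyloxy)homophthalate | COC(=O)Cc1cc(OCc2ccccc2)cc(OCc2ccccc2)c1C(=O)OC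
A5 | alternative 2 | 3,5-bis(benzyloxy)-2-(trimethylsilyl)phenyl trifluoromethanesulfonate | C[Si](C)(C)c1c(OS(=O)(=O)C(F)(F)F)cc(OCc2ccccc2)cc1OCc1ccccc1
A6 | alternative 3 | (2R)-1-[3,5-bis(benzyloxy)phenyl]propan-2-yl (3R)-3-hydroxybutanoate | O[C@H](C)CC(=O)O[C@H](C)Cc1cc(OCc2ccccc2)cc(OCc2ccccc2)c1
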